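**Retrosynthetic overview**
1. Attenol A (24) ⇐ acid cascade of the 8-hydroxy-11-keto-(15S,16R)-cis-epoxide 21, freed from hydrazone 20. The five-membered hemiketal forms first, its C11 oxygen opens the epoxide at C15 (6-exo, inversion) to close the six-membered ring and release 16-OH, and the spiro centre settles last under thermodynamic control.
2. 20 ⇐ linchpin coupling of acetone N,N-dimethylhydrazone 18 (C10–C12) with epoxide 17 (C1–C9) and iodide 12 (C13–C21).
3. 12 ⇐ (R)-Roche ester 1 (C13–C15): Still–Gennari olefination, Sharpless epoxidation (C15, C16), epoxy-triflate alkynylation with 7 (C18–C21), Lindlar reduction.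
4. 17 ⇐ ethyl (R)-4-chloro-3-hydroxybutanoate 13 (C6–C9, C8 stereocentre): Weinreb ketone synthesis, 1,3-anti reduction (C6), chlorohydrin closure.

Assumption: the presumed biosynthesis is read as epoxidation of a (15Z)-olefinic 8-hydroxy-11-ketone followed by epoxide opening by the C11 hemiketal oxygen (the keto-epoxide path known for exo-brevicomin, which gives attenol A and its bicyclic-ketal isomer attenol B from one precursor); atoms carry attenol numbering (C1 = vinyl CH2, C11 = spiro carbon, C21 = CH2OH); the THP acetal carbon, the hydrazone C=N and the hemiketal carbon of 22 are inconsequential mixtures drawn without configuration.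

**Route**

Step 1
Reactants: 1 methyl (2R)-3-hydroxy-2-methylpropanoate
Product: 2 methyl (2R)-3-[(tert-butyldimethylsilyl)oxy]-2-methylpropanoate
Conditions: TBSCl, imidazole, CH2Cl2, 0 → 23 °C
Reagents that add atoms: tert-butyldimethylsilyl chloride (TBSCl), CC(C)(C)[Si](C)(C)Cl
Why: Imidazole-promoted silylation of the only hydroxyl (silyl ether formation) masks C13–OH for the later hydride and organometallic steps, and the C14 stereocentre comes unchanged from the chiral pool.

Step 2
Reactants: 2 methyl (2R)-3-[(tert-butyldimethylsilyl)oxy]-2-methylpropanoate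
Product: 3 (2R)-3-[(tert-butyldimethylsilyl)oxy]-2-methylpropanal
Conditions: i-Bu2AlH (1.05 equiv), CH2Cl2, −78 °C; MeOH, aq. potassium sodium tartrate; used crude at once
Reagents that add atoms: none
Why: Partial ester reduction with i-Bu2AlH stops at the tetrahedral aluminium hemiacetal at −78 °C (DIBAL reduction), and the α-branched aldehyde is used immediately so that C14 does not epimerise.

Step 3
Reactants: 3 (2R)-3-[(tert-butyldimethylsilyl)oxy]-2-methylpropanal
Product: 4 methyl (2Z,4S)-5-[(tert-butyldimethylsilyl)oxy]-4-methylpent-2-enoate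
Conditions: (CF3CH2O)2P(O)CH2CO2Me, KN(SiMe3)2, 18-crown-6, THF, −78 °C
Reagents that add atoms: methyl 2-[bis(2,2,2-trifluoroethoxy)phosphoryl]acetate, COC(=O)CP(=O)(OCC(F)(F)F)OCC(F)(F)F
Why: Still–Gennari variant of the Horner–Wadsworth–Emmons olefination, in which the trifluoroethyl phosphonate with a crown-separated potassium counter-ion eliminates under kinetic control to the Z-enoate (C15=C16, typically >10:1 Z:E) without touching C14.

Step 4
Reactants: 4 methyl (2Z,4S)-5-[(tert-butyldimethylsilyl)oxy]-4-methylpent-2-enoate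
Product: 5 (2Z,4S)-5-[(tert-butyldimethylsilyl)oxy]-4-methylpent-2-en-1-ol
Conditions: i-Bu2AlH (2.5 equiv), CH2Cl2, −78 → −40 °C; aq. potassium sodium tartrate
Reagents that add atoms: none
Why: 1,2-Reduction of the enoate by excess i-Bu2AlH (hydride reduction) gives the Z-allylic alcohol that the epoxidation catalyst needs, with no stereocentre affected.

Step 5
Reactants: 5 (2Z,4S)-5-[(tert-butyldimethylsilyl)oxy]-4-methylpent-2-en-1-ol
Product: 6 [(2R,3S)-3-{(2R)-1-[(tert-butyldimethylsilyl)oxy]propan-2-yl}oxiran-2-yl]methanol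
Conditions: Ti(OiPr)4 (20 mol%), D-(−)-diisopropyl tartrate (24 mol%), t-BuOOH (anhydrous, 2 equiv), 4 Å MS, CH2Cl2, −20 °C
Reagents that add atoms: tert-butyl hydroperoxide, CC(C)(C)OO
Why: Katsuki–Sharpless asymmetric epoxidation, in which the D-(−)-tartrate–titanium catalyst delivers oxygen to the face giving the (2R,3S) cis-epoxy alcohol, which is also the face anti to CH2OTBS in the A(1,3)-minimised conformer (matched case), so C15 and C16 are set relative to C14.

Step 6
Reactants: 6 [(2R,3S)-3-{(2R)-1-[(tert-butyldimethylsilyl)oxy]propan-2-yl}oxiran-2-yl]methanol; 7 2-(but-3-yn-1-yloxy)oxane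
Product: 9 tert-butyldimethyl{(2R)-2-[(2S,3R)-3-{5-(oxan-2-yloxy)pent-2-yn-1-yl}oxiran-2-yl]propoxy}silane, via epoxy triflate 8 (not isolated)
Conditions: 6, n-BuLi, Et2O, −78 °C, then Tf2O, −78 °C; transfer into 7/n-BuLi, THF–DMPU, −78 → −30 °C
Reagents that add atoms: none
Why: The primary epoxy triflate made from the lithium alkoxide and Tf2O undergoes SN2 displacement by the lithium acetylide at low temperature much faster than any attack on the hindered cis-epoxide (alkylation of an alkynyllithium by a sulfonate), forming C17–C18 without touching C15 or C16.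

Step 7
Reactants: 9 tert-butyldimethyl{(2R)-2-[(2S,3R)-3-{5-(oxan-2-yloxy)pent-2-yn-1-yl}oxiran-2-yl]propoxy}silane
Product: 10 tert-butyldimethyl{(2R)-2-[(2S,3R)-3-{(2Z)-5-(oxan-2-yloxy)pent-2-en-1-yl}oxiran-2-yl]propoxy}silane
Conditions: H2 (1 atm), Pd/CaCO3 poisoned with Pb(OAc)2, quinoline, EtOAc, 23 °C
Reagents that add atoms: none
Why: Lindlar semihydrogenation adds H2 syn to the alkyne and stops at the Z-alkene (C18=C19), while the epoxide, silyl ether and acetal are inert.

Step 8
Reactants: 10 tert-butyldimethyl{(2R)-2-[(2S,3R)-3-{(2Z)-5-(oxan-2-yloxy)pent-2-en-1-yl}oxiran-2-yl]propoxy}silane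
Product: 11 (2R)-2-[(2S,3R)-3-{(2Z)-5-(oxan-2-yloxy)pent-2-en-1-yl}oxiran-2-yl]propan-1-ol
Conditions: Bu4NF, AcOH (1:1), THF, 0 → 23 °C
Reagents that add atoms: none
Why: Fluoride-driven desilylation frees C13–OH, and acetic acid buffering keeps the liberated alkoxide from attacking the epoxide.

Step 9
Reactants: 11 (2R)-2-[(2S,3R)-3-{(2Z)-5-(oxan-2-yloxy)pent-2-en-1-yl}oxiran-2-yl]propan-1-ol
Product: 12 (2S,3R)-2-[(2S)-1-iodopropan-2-yl]-3-[(2Z)-5-(oxan-2-yloxy)pent-2-en-1-yl]oxirane
Conditions: I2, PPh3, imidazole, CH2Cl2, 0 °C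
Reagents that add atoms: iodine, [I][I]
Why: Garegg–Samuelsson (Appel-type) iodination converts the primary alcohol through its alkoxyphosphonium ion into the iodide by SN2 at CH2, a standard operation on epoxy alcohols that leaves the epoxide and THP ether intact.

Step 10
Reactants: 13 ethyl (3R)-4-chloro-3-hydroxybutanoate
Product: 14 (3R)-4-chloro-3-hydroxy-N-methoxy-N-methylbutanamide
Conditions: MeNH(OMe)·HCl, i-PrMgCl (3.5 equiv), THF, −20 → 0 °C
Reagents that add atoms: N,O-dimethylhydroxylamine hydrochloride, CNOC.Cl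
Why: Aminolysis of the ester by the chloromagnesium amide of N,O-dimethylhydroxylamine (Weinreb amide formation) runs at low temperature with the hydroxyl held as its magnesium alkoxide and the C8 stereocentre untouched.

Step 11
Reactants: 14 (3R)-4-chloro-3-hydroxy-N-methoxy-N-methylbutanamide
Product: 15 (2R)-1-chloro-2-hydroxynon-8-en-4-one
Conditions: CH2=CH(CH2)3MgBr (2.5 equiv), THF, −40 → 0 °C; aq. NH4Cl
Reagents that add atoms: pent-4-en-1-ylmagnesium bromide, C=CCCC[Mg]Br
Why: Weinreb ketone synthesis, in which the Grignard reagent adds once to give a chelated tetrahedral intermediate that collapses to the ketone only on work-up, the first equivalent having deprotonated the hydroxyl.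

Step 12
Reactants: 15 (2R)-1-chloro-2-hydroxynon-8-en-4-one
Product: 17 (2S)-1-[(2R)-oxiran-2-yl]hept-6-en-2-ol, via chloro diol 16 (not isolated)
Conditions: Me4NBH(OAc)3, MeCN/AcOH (4:1), −30 °C; then 3 M aq. NaOH, 0 → 23 °C
Reagents that add atoms: none
Why: Evans–Saksena reduction, in which the C8 hydroxyl exchanges onto boron and delivers hydride intramolecularly through a chair transition state to give the 1,3-anti diol (C6 = S, about 10:1 or better), after which the basic quench closes the chlorohydrin to the epoxide by intramolecular Williamson substitution at the achiral CH2Cl.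

Step 13
Reactants: 18 acetone N,N-dimethylhydrazone; 17 (2S)-1-[(2R)-oxiran-2-yl]hept-6-en-2-ol; 12 (2S,3R)-2-[(2S)-1-iodopropan-2-yl]-3-[(2Z)-5-(oxan-2-yloxy)pent-2-en-1-yl]oxirane
Product: 20 (6S,8S,14R,15S,16R,18Z)-15,16-epoxy-6,8-dihydroxy-14-methyl-21-(oxan-2-yloxy)henicosa-1,18-dien-11-one N,N-dimethylhydrazone, via hydrazone dialkoxide 19 (not isolated)
Conditions: 18, n-BuLi, THF, −78 → 0 °C; 17 (pre-treated with n-BuLi, THF, −78 °C), 0 → 23 °C; n-BuLi, −78 °C; 12, DMPU, −78 → 0 °C; H2O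
Reagents that add atoms: none
Why: Corey–Enders hydrazone alkylation run twice in one flask, in which the lithium azaenolate opens the terminal epoxide at its CH2 (C9), the second deprotonation occurs at the remaining methyl group, and that azaenolate is alkylated by the primary iodide at −78 to 0 °C where the internal cis-epoxide and the lithium alkoxides do not react, so no stereocentre is formed or disturbed.

Step 14
Reactants: 20 (6S,8S,14R,15S,16R,18Z)-15,16-epoxy-6,8-dihydroxy-14-methyl-21-(oxan-2-yloxy)henicosa-1,18-dien-11-one N,N-dimethylhydrazone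
Product: 24 attenol A [(2S)-1-{(2S,5S,7R,8R)-7-[(1R,3Z)-1,6-dihydroxyhex-3-en-1-yl]-8-methyl-1,6-dioxaspiro[4.5]decan-2-yl}hept-6-en-2-ol], via keto epoxide 21 (not isolated), via hemiketal 22 (not isolated), via attenol A THP ether 23 (not isolated)
Conditions: wet SiO2, CH2Cl2, 23 °C; then CSA (1.3 equiv), 0 → 23 °C; then MeOH, 23 °C; aq. NaHCO3
Reagents that add atoms: water, O
Why: Hydrazone hydrolysis on wet silica unveils the C11 ketone, which closes with 8-OH to the five-membered hemiketal; on protonation of the epoxide the hemiketal oxygen attacks C15 in a 6-exo SN2 opening (inversion at C15, retention at C16, the keto-epoxide ketalization type known from exo-brevicomin) to close the tetrahydropyran with methyl and side chain equatorial, the spiro centre equilibrates under acid to the anomerically stabilised (S) configuration with the bicyclic ketal isomer draining into it, and methanolysis removes the THP group.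

**Compound list**
1 | methyl (2R)-3-hydroxy-2-methylpropanoate, (R)-Roche ester | OC[C@@H](C)C(=O)OC | starting material
2 | methyl (2R)-3-[(tert-butyldimethylsilyl)oxy]-2-methylpropanoate | CC(C)(C)[Si](C)(C)OC[C@@H](C)C(=O)OC | intermediate
3 | (2R)-3-[(tert-butyldimethylsilyl)oxy]-2-methylpropanal | CC(C)(C)[Si](C)(C)OC[C@@H](C)C=O | intermediate
4 | methyl (2Z,4S)-5-[(tert-butyldimethylsilyl)oxy]-4-methylpent-2-enoate | CC(C)(C)[Si](C)(C)OC[C@@H](C)/C=C\C(=O)OC | intermediate
5 | (2Z,4S)-5-[(tert-butyldimethylsilyl)oxy]-4-methylpent-2-en-1-ol | CC(C)(C)[Si](C)(C)OC[C@@H](C)/C=C\CO | intermediate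
6 | [(2R,3S)-3-{(2R)-1-[(tert-butyldimethylsilyl)oxy]propan-2-yl}oxiran-2-yl]methanol | CC(C)(C)[Si](C)(C)OC[C@@H](C)[C@@H]1O[C@@H]1CO | intermediate
7 | 2-(but-3-yn-1-yloxy)oxane (THP ether of but-3-yn-1-ol) | C#CCCOC1CCCCO1 | starting material
8 | [(2R,3S)-3-{(2R)-1-[(tert-butyldimethylsilyl)oxy]propan-2-yl}oxiran-2-yl]methyl trifluoromethanesulfonate | CC(C)(C)[Si](C)(C)OC[C@@H](C)[C@@H]1O[C@@H]1COS(=O)(=O)C(F)(F)F | intermediate (not isolated)
9 | tert-butyldimethyl{(2R)-2-[(2S,3R)-3-{5-(oxan-2-yloxy)pent-2-yn-1-yl}oxiran-2-yl]propoxy}silane | CC(C)(C)[Si](C)(C)OC[C@@H](C)[C@@H]1O[C@@H]1CC#CCCOC1CCCCO1 | intermediate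
10 | tert-butyldimethyl{(2R)-2-[(2S,3R)-3-{(2Z)-5-(oxan-2-yloxy)pent-2-en-1-yl}oxiran-2-yl]propoxy}silane | CC(C)(C)[Si](C)(C)OC[C@@H](C)[C@@H]1O[C@@H]1C/C=C\CCOC1CCCCO1 | intermediate
11 | (2R)-2-[(2S,3R)-3-{(2Z)-5-(oxan-2-yloxy)pent-2-en-1-yl}oxiran-2-yl]propan-1-ol | OC[C@@H](C)[C@@H]1O[C@@H]1C/C=C\CCOC1CCCCO1 | intermediate
12 | (2S,3R)-2-[(2S)-1-iodopropan-2-yl]-3-[(2Z)-5-(oxan-2-yloxy)pent-2-en-1-yl]oxirane | C([C@@H](C)[C@@H]1O[C@@H]1C/C=C\CCOC1CCCCO1)I | intermediate
13 | ethyl (3R)-4-chloro-3-hydroxybutanoate | CCOC(=O)C[C@@H](O)CCl | starting material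
14 | (3R)-4-chloro-3-hydroxy-N-methoxy-N-methylbutanamide | CON(C)C(=O)C[C@@H](O)CCl | intermediate
15 | (2R)-1-chloro-2-hydroxynon-8-en-4-one | C=CCCCC(=O)C[C@@H](O)CCl | intermediate
16 | (2R,4S)-1-chloronon-8-ene-2,4-diol | C=CCCC[C@H](O)C[C@@H](O)CCl | intermediate (not isolated)
17 | (2S)-1-[(2R)-oxiran-2-yl]hept-6-en-2-ol | C=CCCC[C@H](O)C[C@@H]1CO1 | intermediate
18 | acetone N,N-dimethylhydrazone | CC(C)=NN(C)C | starting material
19 | dilithium dialkoxide of (5S,7S)-5,7-dihydroxydodec-11-en-2-one N,N-dimethylhydrazone | [Li+].[Li+].C=CCCC[C@H]([O-])C[C@@H]([O-])CCC(C)=NN(C)C | intermediate (not isolated)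
20 | (6S,8S,14R,15S,16R,18Z)-15,16-epoxy-6,8-dihydroxy-14-methyl-21-(oxan-2-yloxy)henicosa-1,18-dien-11-one N,N-dimethylhydrazone | C=CCCC[C@H](O)C[C@@H](O)CCC(=NN(C)C)CC[C@@H](C)[C@@H]1O[C@@H]1C/C=C\CCOC1CCCCO1 | intermediate
21 | (6S,8S,14R,15S,16R,18Z)-15,16-epoxy-6,8-dihydroxy-14-methyl-21-(oxan-2-yloxy)henicosa-1,18-dien-11-one | C=CCCC[C@H](O)C[C@@H](O)CCC(=O)CC[C@@H](C)[C@@H]1O[C@@H]1C/C=C\CCOC1CCCCO1 | intermediate (not isolated)
22 | (5S)-5-[(2S)-2-hydroxyhept-6-en-1-yl]-2-{(3R)-3-[(2S,3R)-3-{(2Z)-5-(oxan-2-yloxy)pent-2-en-1-yl}oxiran-2-yl]butyl}oxolan-2-ol | C=CCCC[C@H](O)C[C@@H]1CCC(O)(CC[C@@H](C)[C@@H]2O[C@@H]2C/C=C\CCOC2CCCCO2)O1 | intermediate (not isolated)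
23 | attenol A 21-O-(oxan-2-yl) ether | C=CCCC[C@H](O)C[C@@H]1CC[C@@]2(CC[C@@H](C)[C@H]([C@H](O)C/C=C\CCOC3CCCCO3)O2)O1 | intermediate (not isolated)
24 | attenol A, (2S)-1-{(2S,5S,7R,8R)-7-[(1R,3Z)-1,6-dihydroxyhex-3-en-1-yl]-8-methyl-1,6-dioxaspiro[4.5]decan-2-yl}hept-6-en-2-ol | C=CCCC[C@H](O)C[C@@H]1CC[C@@]2(CC[C@@H](C)[C@H]([C@H](O)C/C=C\CCO)O2)O1 | target

**Step count**
Total: 14 steps. Longest linear sequence: 11 steps (steps 1–9, then 13 and 14).

**Steps most likely to fail, with fallbacks**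

Step 14 (hydrazone release and epoxide-opening ketalization). The risks are intermolecular opening of the epoxide before the ketone is free, and an unfavourable spiroketal/bicyclic-ketal ratio. The fallback makes the C15–O bond earlier by neighbouring-group delivery and then closes both rings by ordinary thermodynamic ketalization of a trihydroxy ketone. It sets out from 11 and returns at 24. Alcohol 11 is acylated with Boc2O/DMAP to tert-butyl carbonate F1. BF3·OEt2 in CH2Cl2 at −78 °C lets the carbonate carbonyl open the epoxide at C15 (6-exo, inversion) to give cyclic carbonate F2. K2CO3 in MeOH gives triol F3, which already has the (14R,15R,16R) configuration. I2/PPh3/imidazole selects the primary hydroxyl to give iodo diol F4, and 2,2-dimethoxypropane/PPTS gives acetonide F5. F5 takes the place of 12 in the coupling of step 13 and gives hydrazone F6. Aqueous acid followed by MeOH removes hydrazone, acetonide and THP, and the 8,15,16-trihydroxy-11-ketone closes to 24.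

Step 13 (three-component hydrazone coupling through polylithiated intermediates). The risks are poor second metalation in the presence of two alkoxides and elimination of the β-branched iodide. The fallback changes the three-carbon linchpin to allyl acetoacetate and sets out from 17 and 12, returning at 21. The dianion of allyl acetoacetate (NaH, then n-BuLi, THF, 0 °C; excess, since 17 carries a free hydroxyl) opens epoxide 17 at C9 to give β-keto ester F7. Cs2CO3 in DMF alkylates the doubly activated C12 of F7 with iodide 12 to give β-keto ester F8. Pd(PPh3)4 with morpholine removes the allyl ester with loss of CO2 under neutral conditions and gives keto epoxide 21, which enters step 14 at the CSA stage.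

Step 6 (alkynylation of the epoxy triflate). The risks are decomposition of the triflate and competing attack at the epoxide. The fallback builds the C15=C16 alkene by Wittig reaction with the whole C16–C21 chain and introduces the epoxide afterwards under substrate control. It sets out from 3 and 7 and returns at 9. Lithiated 7 (n-BuLi, BF3·OEt2, THF, −78 °C) opens oxirane to give alcohol F9. I2/PPh3/imidazole gives iodide F10, and PPh3 in MeCN at 80 °C gives phosphonium iodide F11. The ylide from F11 (NaN(SiMe3)2, THF, −78 °C) and aldehyde 3 give Z-enyne F12. mCPBA with NaHCO3 in CH2Cl2 at 0 °C epoxidises the only alkene from the face anti to CH2OTBS (A(1,3) control) to give 9. The diastereoselectivity of this epoxidation is expected to be lower than in step 5.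

**Further compounds**
F1 | step 14 | tert-butyl (2R)-2-[(2S,3R)-3-{(2Z)-5-(oxan-2-yloxy)pent-2-en-1-yl}oxiran-2-yl]propyl carbonate | CC(C)(C)OC(=O)OC[C@@H](C)[C@@H]1O[C@@H]1C/C=C\CCOC1CCCCO1
F2 | step 14 | (4R,5R)-4-[(1R,3Z)-1-hydroxy-6-(oxan-2-yloxy)hex-3-en-1-yl]-5-methyl-1,3-dioxan-2-one | O=C1OC[C@@H](C)[C@H]([C@H](O)C/C=C\CCOC2CCCCO2)O1
F3 | step 14 | (2R,3R,4R,6Z)-2-methyl-9-(oxan-2-yloxy)non-6-ene-1,3,4-triol | OC[C@@H](C)[C@@H](O)[C@H](O)C/C=C\CCOC1CCCCO1
F4 | step 14 | (2S,3R,4R,6Z)-1-iodo-2-methyl-9-(oxan-2-yloxy)non-6-ene-3,4-diol | C([C@@H](C)[C@@H](O)[C@H](O)C/C=C\CCOC1CCCCO1)I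
F5 | step 14 | (4R,5R)-4-[(2S)-1-iodopropan-2-yl]-2,2-dimethyl-5-[(2Z)-5-(oxan-2-yloxy)pent-2-en-1-yl]-1,3-dioxolane | C([C@@H](C)[C@H]1OC(C)(C)O[C@@H]1C/C=C\CCOC1CCCCO1)I
F6 | step 14 | (6S,8S,14R,15R,16R,18Z)-6,8-dihydroxy-15,16-(isopropylidenedioxy)-14-methyl-21-(oxan-2-yloxy)henicosa-1,18-dien-11-one N,N-dimethylhydrazone | C=CCCC[C@H](O)C[C@@H](O)CCC(=NN(C)C)CC[C@@H](C)[C@H]1OC(C)(C)O[C@@H]1C/C=C\CCOC1CCCCO1
F7 | step 13 | prop-2-en-1-yl (6S,8S)-6,8-dihydroxy-3-oxotridec-12-enoate | C=CCCC[C@H](O)C[C@@H](O)CCC(=O)CC(=O)OCC=C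
F8 | step 13 | prop-2-en-1-yl (6S,8S)-6,8-dihydroxy-3-oxo-2-{(2R)-2-[(2S,3R)-3-{(2Z)-5-(oxan-2-yloxy)pent-2-en-1-yl}oxiran-2-yl]propyl}tridec-12-enoate (C2 epimers) | C=CCCC[C@H](O)C[C@@H](O)CCC(=O)C(C[C@@H](C)[C@@H]1O[C@@H]1C/C=C\CCOC1CCCCO1)C(=O)OCC=C
F9 | step 6 | 6-(oxan-2-yloxy)hex-3-yn-1-ol | OCCC#CCCOC1CCCCO1
F10 | step 6 | 2-[(6-iodohex-3-yn-1-yl)oxy]oxane | C(CC#CCCOC1CCCCO1)I
F11 | step 6 | [6-(oxan-2-yloxy)hex-3-yn-1-yl]triphenylphosphonium iodide | [I-].C(CC#CCCOC1CCCCO1)[P+](c1ccccc1)(c1ccccc1)c1ccccc1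
F12 | step 6 | tert-butyldimethyl{[(2S,3Z)-2-methyl-9-(oxan-2-yloxy)non-3-en-6-yn-1-yl]oxy}silane | CC(C)(C)[Si](C)(C)OC[C@@H](C)/C=C\CC#CCCOC1CCCCO1
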